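The route rests on cutting the C3'–C6'' biaryl bond between ring B of flavone unit 1 and ring A of flavone unit 2. Both termini carry an ortho oxygen (O4' and O5''). C6''–H is the only C–H ortho to O5'', since C4a'' is quaternary and C8'' lies para. Tying O4' to O5'' through one CH2 lets a palladium-catalysed C–H arylation forge the hindered bond, fix the 6''-regiochemistry and close a seven-membered dibenzo-1,3-dioxepine in one operation. The precursor 11 is a 3'-bromo bis-flavone tetrabenzyl ether bridged O4'–CH2–O5''. Chelation-directed reductive opening then turns the bridge carbon into the 4'-methoxy group.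

Key step: step 8

Remark on the chemistry: the target SMILES carries no stereodescriptor, so the C3'–C6'' axis is treated as configurationally unassigned and needs no control. Unprimed and primed locants belong to flavone unit 1 (rings A, C, B). Doubly and triply primed locants belong to flavone unit 2.

Step 1
Reactants: 1 2,4,6-trihydroxyacetophenone
Product: 2 2-hydroxy-4,6-bis(benzyloxy)acetophenone
Conditions: BnBr (2.1 equiv), K2CO3, DMF, rt to 50 °C
Reagents that add atoms: benzyl bromide, BrCc1ccccc1
Why: Williamson etherification takes the 4-OH and one of the two equivalent ortho hydroxyls, after which the last hydroxyl is hydrogen-bonded to the acetyl C=O and is too poor a nucleophile to react under carbonate conditions.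

Step 2
Reactants: 2 2-hydroxy-4,6-bis(benzyloxy)acetophenone; 3 3-bromo-4-hydroxybenzaldehyde
Product: 4 (E)-2'-hydroxy-4',6'-bis(benzyloxy)-3-bromo-4-hydroxychalcone
Conditions: KOH (50% aq, excess), EtOH–THF, rt, 48 h; then 1 M HCl
Reagents that add atoms: none
Why: Claisen–Schmidt condensation of the ketone enolate with a non-enolisable aldehyde gives the conjugated E-enone under thermodynamic control after E1cB loss of water, and the ortho bromine weakens the donor strength of the 4-phenoxide enough for the unprotected aldehyde to react, which saves a protection and deprotection pair.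

Step 3
Reactants: 4 (E)-2'-hydroxy-4',6'-bis(benzyloxy)-3-bromo-4-hydroxychalcone
Product: 5 3'-bromo-4'-hydroxy-5,7-bis(benzyloxy)flavone
Conditions: I2 (10 mol %), DMSO, 120 °C
Reagents that add atoms: none
Why: This is the iodine-catalysed oxidative cyclisation of a 2'-hydroxychalcone (oxa-Michael closure, alpha-iodination, loss of HI, DMSO as terminal oxidant), a standard flavone synthesis that tolerates benzyl ethers, the aryl bromide and a free 4'-phenol while iodine stays catalytic.

Step 4
Reactants: 5 3'-bromo-4'-hydroxy-5,7-bis(benzyloxy)flavone; 6 chloromethyl methyl sulfide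
Product: 7 3'-bromo-4'-(methylsulfanylmethoxy)-5,7-bis(benzyloxy)flavone
Conditions: NaH, DMF, 0 °C; then 6, 0 °C to rt
Reagents that add atoms: chloromethyl methyl sulfide (compound 6), CSCCl
Why: Williamson-type O-alkylation of the only free and acidic phenol with an alpha-chloro sulfide is the standard entry to aryl methylthiomethyl ethers.

Step 5
Reactants: 7 3'-bromo-4'-(methylsulfanylmethoxy)-5,7-bis(benzyloxy)flavone
Product: 8 3'-bromo-4'-(chloromethoxy)-5,7-bis(benzyloxy)flavone
Conditions: SO2Cl2 (1.0 equiv), cyclohexene (3 equiv), CH2Cl2, −20 to 0 °C; evaporate, use crude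
Reagents that add atoms: sulfuryl chloride, O=S(=O)(Cl)Cl
Why: In this chlorinolysis of an O,S-acetal the sulfur is by far the most nucleophilic site, its chlorosulfonium salt collapses to the aryl chloromethyl ether, and one equivalent of SO2Cl2 in the cold with cyclohexene as sulfenyl chloride trap keeps the electron-rich ring A and C3 from being chlorinated or sulfenylated.

Step 6
Reactants: 9 apigenin
Product: 10 7,4'-di-O-benzylapigenin
Conditions: BnBr (2.2 equiv), K2CO3, DMF, rt to 50 °C
Reagents that add atoms: benzyl bromide, BrCc1ccccc1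
Why: Williamson etherification follows the acidity order 7-OH, 4'-OH, then 5-OH, so the 5-OH, hydrogen-bonded to C4=O, stays free with two equivalents of halide.

Step 7
Reactants: 8 3'-bromo-4'-(chloromethoxy)-5,7-bis(benzyloxy)flavone; 10 7,4'-di-O-benzylapigenin
Product: 11 O4'–CH2–O5''-bridged 3'-bromo bis-flavone tetrabenzyl ether
Conditions: 10 (1.2 equiv), NaH (1.3 equiv), DMF, 0 °C; then crude 8 in THF, 0 °C to rt
Reagents that add atoms: none
Why: Williamson-type SN2 displacement on an alpha-chloro ether is the known entry to unsymmetrical diaryloxymethanes, with NaH breaking the 5-OH to C4=O hydrogen bond irreversibly and the very reactive electrophile offsetting the modest nucleophilicity of the peri phenoxide.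

Step 8
Reactants: 11 O4'–CH2–O5''-bridged 3'-bromo bis-flavone tetrabenzyl ether
Product: 12 dibenzo[d,f][1,3]dioxepine-bridged 3',6''-biflavone tetrabenzyl ether
Conditions: Pd(OAc)2 (10 mol %), PCy3·HBF4 (20 mol %), PivOH (30 mol %), K2CO3 (2.5 equiv), DMA (0.02 M), 110 °C, argon
Reagents that add atoms: none
Why: Zerovalent palladium formed from Pd(OAc)2 and PCy3 inserts into C3'–Br, pivalate removes C6''–H by concerted metalation-deprotonation, and reductive elimination from the diarylpalladium species forms C3'–C6''. The closest known reaction type is the intramolecular direct arylation of tethered aryl bromides under Pd(OAc)2/PCy3/pivalate conditions, which closes dibenzo-fused seven-membered rings, including bis(aryloxy) substrates joined through a one-atom O–Si–O bridge. The single new ring, the dibenzo[d,f][1,3]dioxepine, closes by ring-contracting C(sp2)–C(sp2) reductive elimination from an eight-membered palladacycle (Pd, C3', C4', O4', CH2, O5'', C5'', C6''). No stereocentre is created, and the twisted biaryl axis of 12 forms as a racemate, which is of no consequence because the bridge is opened in step 9. The step needs 6''- over 8''-arylation and ring closure over intermolecular coupling: C6'' is the only C–H carbon ortho to the tether-bearing O5'' (C4a'' is quaternary, C8'' is para and beyond a three-atom bridge), the peri C4''=O turns the O5''–CH2 bond towards C6'', and high dilution suppresses oligomers. The C6''–H bond, flanked by O5'' and O7'', is also the most acidic arene C–H within reach, which favours the deprotonative metalation.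

Step 9
Reactants: 12 dibenzo[d,f][1,3]dioxepine-bridged 3',6''-biflavone tetrabenzyl ether
Product: 13 5,5''-dihydroxy-4'-methoxy-7,7'',4'''-tris(benzyloxy)-3',6''-biflavone
Conditions: TiCl4 (3 equiv), Et3SiH (10 equiv), CH2Cl2, −78 to 0 °C; then aq NaHCO3
Reagents that add atoms: none
Why: Proposed new method: TiCl4 binds as a six-membered chelate between C4''=O and O5'', which makes the 5''-aryloxide the better leaving group of the unsymmetrical diaryl formal, so the O5''–CH2 bond ionises to the O4'-stabilised oxocarbenium ion, which Et3SiH reduces irreversibly to the 4'-methyl ether with help from relief of the dioxepine twist, while a second chelate at C4=O/O5 removes the peri 5-O-benzyl group as benzyl chloride, a planned loss because all benzyl groups leave in step 10; the closest known reaction types are the TiCl4/Et3SiH reductive cleavage of dialkyl and benzylidene acetals to ethers with chelation-controlled regiochemistry and the Lewis acid dealkylation of 5-alkoxyflavones.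

Step 10
Reactants: 13 5,5''-dihydroxy-4'-methoxy-7,7'',4'''-tris(benzyloxy)-3',6''-biflavone
Product: 14 4'-O-methylrobustaflavone (target)
Conditions: H2 (1 atm), 10% Pd/C, THF–MeOH, rt
Reagents that add atoms: none
Why: Catalytic hydrogenolysis of aryl benzyl ethers at atmospheric pressure and room temperature leaves the flavone C2=C3 bonds, the carbonyls and the aryl methyl ether untouched, as is usual for benzylated flavones.

Compound list
1 | 2,4,6-trihydroxyacetophenone | CC(=O)c1c(O)cc(O)cc1O | starting material
2 | 2-hydroxy-4,6-bis(benzyloxy)acetophenone | CC(=O)c1c(O)cc(OCc2ccccc2)cc1OCc1ccccc1 | intermediate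
3 | 3-bromo-4-hydroxybenzaldehyde | O=Cc1ccc(O)c(Br)c1 | starting material
4 | (E)-2'-hydroxy-4',6'-bis(benzyloxy)-3-bromo-4-hydroxychalcone | O=C(/C=C/c1ccc(O)c(Br)c1)c1c(O)cc(OCc2ccccc2)cc1OCc1ccccc1 | intermediate
5 | 3'-bromo-4'-hydroxy-5,7-bis(benzyloxy)flavone | O=c1cc(-c2ccc(O)c(Br)c2)oc2cc(OCc3ccccc3)cc(OCc3ccccc3)c12 | intermediate
6 | chloromethyl methyl sulfide | CSCCl | starting material
7 | 3'-bromo-4'-(methylsulfanylmethoxy)-5,7-bis(benzyloxy)flavone | CSCOc1ccc(-c2cc(=O)c3c(OCc4ccccc4)cc(OCc4ccccc4)cc3o2)cc1Br | intermediate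
8 | 3'-bromo-4'-(chloromethoxy)-5,7-bis(benzyloxy)flavone | ClCOc1ccc(-c2cc(=O)c3c(OCc4ccccc4)cc(OCc4ccccc4)cc3o2)cc1Br | intermediate
9 | apigenin | O=c1cc(-c2ccc(O)cc2)oc2cc(O)cc(O)c12 | starting material
10 | 7,4'-di-O-benzylapigenin | O=c1cc(-c2ccc(OCc3ccccc3)cc2)oc2cc(OCc3ccccc3)cc(O)c12 | intermediate
11 | O4'–CH2–O5''-bridged 3'-bromo bis-flavone tetrabenzyl ether | O=c1cc(-c2ccc(OCOc3cc(OCc4ccccc4)cc4oc(-c5ccc(OCc6ccccc6)cc5)cc(=O)c34)c(Br)c2)oc2cc(OCc3ccccc3)cc(OCc3ccccc3)c12 | intermediate
12 | dibenzo[d,f][1,3]dioxepine-bridged 3',6''-biflavone tetrabenzyl ether | O=c1cc(-c2ccc3c(c2)-c2c(OCc5ccccc5)cc4oc(-c5ccc(OCc6ccccc6)cc5)cc(=O)c4c2OCO3)oc2cc(OCc3ccccc3)cc(OCc3ccccc3)c12 | intermediate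
13 | 5,5''-dihydroxy-4'-methoxy-7,7'',4'''-tris(benzyloxy)-3',6''-biflavone | COc1ccc(-c2cc(=O)c3c(O)cc(OCc4ccccc4)cc3o2)cc1-c1c(OCc2ccccc2)cc2oc(-c3ccc(OCc4ccccc4)cc3)cc(=O)c2c1O | intermediate
14 | 4'-O-methylrobustaflavone (CNP0197234.0) | COc1ccc(-c2cc(=O)c3c(O)cc(O)cc3o2)cc1-c1c(O)cc2oc(-c3ccc(O)cc3)cc(=O)c2c1O | target

Total step count: 10. Longest linear sequence: 9 (steps 1 to 5, then 7 to 10); step 6 is the side branch.

Steps most likely to fail

Step 9 (the labelled step). Hydride transfer from the silane may be slower than chloride capture or re-closure of the opened bridge, so the bridge carbon would be lost by hydrolysis on work-up. Long exposure could also start ionic reduction of the titanium-activated pyranone rings, or shift the cationic CH2 onto O7''. The fallback uses known chemistry, sets out from 12 and returns at 13. BCl3 (2.2 equiv, one per peri site, CH2Cl2, −78 °C) carries out the established chelation-directed cleavage of ethers and formals next to the flavone carbonyl. After aqueous work-up it should give 4',5,5''-trihydroxy-7,7'',4'''-tris(benzyloxy)-3',6''-biflavone F1. This is also what an incomplete step 9 would deliver, so no material is stranded. MeI (1.1 equiv) with K2CO3 in acetone at rt then methylates only the non-chelated 4'-OH and gives 13.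

Step 8. After oxidative addition, the congested deprotonative metalation may lose out to protodepalladation, for instance after a palladium shift to the acetal CH2. That would mean loss of bromine without ring closure, or intermolecular arylation. The fallback sets out from 5 and 10 and returns at 14, and it makes the bond intermolecularly by Suzuki–Miyaura coupling.
- Methylation of 5 (MeI, K2CO3, acetone) should give 3'-bromo-4'-methoxy-5,7-bis(benzyloxy)flavone F2.
- Miyaura borylation (B2pin2, PdCl2(dppf), KOAc, dioxane, 90 °C) then gives 3'-(pinacolboryl)-4'-methoxy-5,7-bis(benzyloxy)flavone F3.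
- In parallel, 10 is iodinated ortho to its free 5-OH with benzyltrimethylammonium dichloroiodate and CaCO3 in CH2Cl2–MeOH, giving 6-iodo-7,4'-di-O-benzylapigenin F4.
- F4 is benzylated at O5 (BnBr, K2CO3, DMF, 70 °C) to 6-iodo-5,7,4'-tris(benzyloxy)flavone F5.
- Coupling of F3 with F5 (Pd(OAc)2, SPhos, K3PO4, toluene–water, 100 °C) should give 4'-O-methylrobustaflavone pentabenzyl ether F6.
- Hydrogenolysis under the conditions of step 10 gives 14.

Step 5. Electrophilic chlorination or sulfenylation of the electron-rich ring A or of C3 may compete with attack at sulfur, and the chloromethyl ether may hydrolyse on handling. The fallback sets out from 3 (with 6, 10 and 2) and returns at 11. It moves the sulfur-to-chlorine exchange onto the electron-poor aldehyde and builds flavone unit 1 last.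
- Alkylation of 3 with 6 (NaH, DMF) should give 3-bromo-4-(methylsulfanylmethoxy)benzaldehyde F7.
- SO2Cl2 in CH2Cl2 at 0 °C converts F7 into 3-bromo-4-(chloromethoxy)benzaldehyde F8. This cheap electrophile can be used in excess against the sodium salt of 10.
- The coupling gives 5-O-[(2-bromo-4-formylphenoxy)methyl]-7,4'-di-O-benzylapigenin F9.
- Claisen–Schmidt condensation of F9 with 2 (KOH, EtOH–THF, rt) gives the acetal-linked flavone–chalcone F10.
- I2 (10 mol %) in DMSO at 120 °C closes ring C of unit 1 to give 11.

Further compounds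
F1 | step 9 | 4',5,5''-trihydroxy-7,7'',4'''-tris(benzyloxy)-3',6''-biflavone | Oc1ccc(-c2cc(=O)c3c(O)cc(OCc4ccccc4)cc3o2)cc1-c1c(OCc2ccccc2)cc2oc(-c3ccc(OCc4ccccc4)cc3)cc(=O)c2c1O
F2 | step 8 | 3'-bromo-4'-methoxy-5,7-bis(benzyloxy)flavone | COc1ccc(-c2cc(=O)c3c(OCc4ccccc4)cc(OCc4ccccc4)cc3o2)cc1Br
F3 | step 8 | 3'-(pinacolboryl)-4'-methoxy-5,7-bis(benzyloxy)flavone | COc1ccc(-c2cc(=O)c3c(OCc4ccccc4)cc(OCc4ccccc4)cc3o2)cc1B1OC(C)(C)C(C)(C)O1
F4 | step 8 | 6-iodo-7,4'-di-O-benzylapigenin | O=c1cc(-c2ccc(OCc3ccccc3)cc2)oc2cc(OCc3ccccc3)c(I)c(O)c12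
F5 | step 8 | 6-iodo-5,7,4'-tris(benzyloxy)flavone | O=c1cc(-c2ccc(OCc3ccccc3)cc2)oc2cc(OCc3ccccc3)c(I)c(OCc3ccccc3)c12
F6 | step 8 | 4'-O-methylrobustaflavone pentabenzyl ether | COc1ccc(-c2cc(=O)c3c(OCc4ccccc4)cc(OCc4ccccc4)cc3o2)cc1-c1c(OCc2ccccc2)cc2oc(-c3ccc(OCc4ccccc4)cc3)cc(=O)c2c1OCc1ccccc1
F7 | step 5 | 3-bromo-4-(methylsulfanylmethoxy)benzaldehyde | CSCOc1ccc(C=O)cc1Br
F8 | step 5 | 3-bromo-4-(chloromethoxy)benzaldehyde | ClCOc1ccc(C=O)cc1Br
F9 | step 5 | 5-O-[(2-bromo-4-formylphenoxy)methyl]-7,4'-di-O-benzylapigenin | O=Cc1ccc(OCOc2cc(OCc3ccccc3)cc3oc(-c4ccc(OCc5ccccc5)cc4)cc(=O)c23)c(Br)c1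
F10 | step 5 | acetal-linked flavone–chalcone, (E) | O=C(/C=C/c1ccc(OCOc2cc(OCc3ccccc3)cc3oc(-c4ccc(OCc5ccccc5)cc4)cc(=O)c23)c(Br)c1)c1c(O)cc(OCc2ccccc2)cc1OCc1ccccc1
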